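**Retrosynthetic overview**

1. Numbering (drimane): ring A = C1–C5/C10, ring B = C5–C10, C11 = OCH2 on C9, C12 = CH2 on C8. The last disconnection is C9–C11: an SE2′ (Hosomi–Sakurai) attack of a ring-B allylsilane on the aryloxymethyl cation of the coumarin half joins the two halves, sets C9 and moves the alkene to C8=C12 in one step.
2. Enabling feature: the allylsilane C12(SiMe3)–C8=C9 in ring B of a cis-fused decalin. C9 is its γ-carbon, and the convex face (that of C10–CH3 and C5–H) is the open one.
3. Allylsilane ⇐ enol triflate (Negishi) ⇐ regiospecific Δ8(9) enolate ⇐ Me2CuLi addition to the C8(=O)–C9=C10 enone, which sets C10 cis to C5–H.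
4. Enone ⇐ 6-methoxy-2-tetralone: C4 gem-dimethyl by enolate methylation, C3 by CBS reduction, ring B unmasked by Birch reduction/hydrolysis, C5 by catalyst-controlled β,γ→α,β isomerisation.
5. Rings: no carbocycle is built. Ring A and ring B (aromatic, dearomatised in step 3) come with the tetralone; the coumarin comes with isofraxidin, used as its pivaloyloxymethyl ether.

Key step: step 9

Remark: in step 4 the quinidine-series catalyst is assumed to be the antipode that protonates C5 anti to the C3 hydroxyl; if the sense is the reverse, the quinine-series pseudoenantiomer takes its place.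

**Route**

Step 1
Reactants: 1 6-methoxy-3,4-dihydronaphthalen-2(1H)-one (6-methoxy-2-tetralone)
Product: 2 6-methoxy-1,1-dimethyl-3,4-dihydronaphthalen-2(1H)-one
Conditions: NaH (2.3 equiv), MeI (3 equiv), THF, 0 °C → rt
Reagents that add atoms: iodomethane, CI
Why: Enolate alkylation: C1 of a 2-tetralone is benzylic and α to the ketone, so both deprotonations and both methylations occur there and give the gem-dimethyl carbon (future C4) without forming a stereocentre.

Step 2
Reactants: 2 6-methoxy-1,1-dimethyl-3,4-dihydronaphthalen-2(1H)-one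
Product: 3 (2S)-6-methoxy-1,1-dimethyl-1,2,3,4-tetrahydronaphthalen-2-ol
Conditions: (R)-2-methyl-CBS-oxazaborolidine (10 mol%), BH3·SMe2, THF, −20 °C; MeOH quench
Reagents that add atoms: none
Why: Corey–Bakshi–Shibata reduction: the (R)-oxazaborolidine–borane complex binds the ketone with the tert-alkyl flank (ArCMe2) as the large group and delivers hydride to one face, which sets C3 as (S) by reagent control.

Step 3
Reactants: 3 (2S)-6-methoxy-1,1-dimethyl-1,2,3,4-tetrahydronaphthalen-2-ol
Product: 5 (6S)-6-hydroxy-5,5-dimethyl-3,4,5,6,7,8-hexahydronaphthalen-2(1H)-one, via enol ether 4 (not isolated)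
Conditions: Li, NH3(l), THF, t-BuOH, −78 → −33 °C; then (CO2H)2, MeOH–H2O, rt
Reagents that add atoms: water, O
Why: Birch reduction protonates the unsubstituted ring carbons C6 and C9 and leaves the enol ether and the tetrasubstituted C5=C10 alkene, and oxalic acid hydrolyses only the enol ether, so the β,γ-unsaturated ketone is obtained without conjugation and C3 is untouched.

Step 4
Reactants: 5 (6S)-6-hydroxy-5,5-dimethyl-3,4,5,6,7,8-hexahydronaphthalen-2(1H)-one
Product: 6 (4aR,6S)-6-hydroxy-5,5-dimethyl-4,4a,5,6,7,8-hexahydronaphthalen-2(3H)-one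
Conditions: cinchona-derived 9-amino-9-deoxy primary–tertiary diamine catalyst (quinidine series, 10 mol%), carboxylic acid co-catalyst (20 mol%), toluene, 0 °C → rt
Reagents that add atoms: none
Why: Amine-catalysed enantioselective olefin isomerisation, a known reaction of β,γ-unsaturated cyclohexenones made from anisoles by Birch reduction: the catalyst forms the dienamine N–C8=C9–C10=C5 and its ammonium group protonates C5 on the face anti to the C3 hydroxyl, which sets C5 (H cis to C3–H) under catalyst control in the sense that also gives the diequatorial, thermodynamically preferred isomer.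

Step 5
Reactants: 6 (4aR,6S)-6-hydroxy-5,5-dimethyl-4,4a,5,6,7,8-hexahydronaphthalen-2(3H)-one
Product: 7 (2S,8aR)-1,1-dimethyl-6-oxo-1,2,3,4,6,7,8,8a-octahydronaphthalen-2-yl acetate
Conditions: Ac2O, pyridine, DMAP (cat.), CH2Cl2, rt
Reagents that add atoms: acetic anhydride, CC(=O)OC(C)=O
Why: DMAP-catalysed acyl transfer esterifies the hindered secondary alcohol with retention at C3, and the acetate of the target can be installed this early because the following cuprate and organozinc steps tolerate esters.

Step 6
Reactants: 7 (2S,8aR)-1,1-dimethyl-6-oxo-1,2,3,4,6,7,8,8a-octahydronaphthalen-2-yl acetate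
Product: 9 (2S,4aR,8aR)-1,1,4a-trimethyl-6-{[(trifluoromethyl)sulfonyl]oxy}-1,2,3,4,4a,7,8,8a-octahydronaphthalen-2-yl acetate, via lithium enolate 8 (not isolated)
Conditions: Me2CuLi (from MeLi and CuI, 2.5 equiv), Et2O, −78 → 0 °C; then PhNTf2, THF, −78 °C → rt; aq. NH4Cl
Reagents that add atoms: lithium dimethylcuprate, [Li+].C[Cu-]C; N-phenyl-bis(trifluoromethanesulfonimide), O=S(=O)(N(c1ccccc1)S(=O)(=O)C(F)(F)F)C(F)(F)F
Why: Conjugate addition of the Gilman cuprate sets C10: as in cuprate additions to Δ1(9)-2-octalones the methyl enters cis to C5–H (the opposite trajectory is 1,3-syn to the axial C4 methyl), which gives the cis ring fusion, and the regiospecific Δ8(9) lithium enolate is O-triflated before it can equilibrate.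

Step 7
Reactants: 9 (2S,4aR,8aR)-1,1,4a-trimethyl-6-{[(trifluoromethyl)sulfonyl]oxy}-1,2,3,4,4a,7,8,8a-octahydronaphthalen-2-yl acetate
Product: 10 (2S,4aS,8aR)-1,1,4a-trimethyl-6-[(trimethylsilyl)methyl]-1,2,3,4,4a,7,8,8a-octahydronaphthalen-2-yl acetate
Conditions: Me3SiCH2MgCl, ZnCl2, THF, 0 °C; then 9, Pd(PPh3)4 (5 mol%), rt → 50 °C; chromatography on Et3N-deactivated silica
Reagents that add atoms: (trimethylsilyl)methylzinc chloride, C[Si](C)(C)C[Zn]Cl (made in the flask from (trimethylsilyl)methylmagnesium chloride, C[Si](C)(C)C[Mg]Cl, and ZnCl2)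
Why: Negishi cross-coupling: oxidative addition of Pd(0) into the vinyl C–OTf bond, transmetalation with the β-hydrogen-free silylmethylzinc and reductive elimination give the allylsilane with the alkene fixed at C8=C9, the organozinc leaves the acetate alone, and no stereocentre is touched.

Step 8
Reactants: 11 isofraxidin (7-hydroxy-6,8-dimethoxy-2H-chromen-2-one)
Product: 12 [(6,8-dimethoxy-2-oxo-2H-chromen-7-yl)oxy]methyl 2,2-dimethylpropanoate
Conditions: chloromethyl pivalate, K2CO3, NaI (cat.), DMF, rt
Reagents that add atoms: chloromethyl pivalate, CC(C)(C)C(=O)OCCl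
Why: Williamson-type O-alkylation of the acidic 7-hydroxycoumarin by the iodide formed in situ (Finkelstein) from chloromethyl pivalate; the bulky pivalate suppresses acyl transfer to the phenoxide and the product is a stable precursor of the aryloxymethyl cation.

Step 9
Reactants: 10 (2S,4aS,8aR)-1,1,4a-trimethyl-6-[(trimethylsilyl)methyl]-1,2,3,4,4a,7,8,8a-octahydronaphthalen-2-yl acetate; 12 [(6,8-dimethoxy-2-oxo-2H-chromen-7-yl)oxy]methyl 2,2-dimethylpropanoate
Product: 14 (2S,4aR,5R,8aR)-5-{[(6,8-dimethoxy-2-oxo-2H-chromen-7-yl)oxy]methyl}-1,1,4a-trimethyl-6-methylidenedecahydronaphthalen-2-yl acetate (CNP0270939.1), via oxocarbenium triflate 13 (not isolated)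
Conditions: TMSOTf (1.2 equiv), 2,6-di-tert-butyl-4-methylpyridine (0.5 equiv), CH2Cl2, −78 → −40 °C; Et3N quench
Reagents that add atoms: none
Why: TMSOTf silylates the pivalate carbonyl of 12 and expels trimethylsilyl pivalate to give the aryloxymethyl oxocarbenium ion 13; the γ-carbon C9 of allylsilane 10 attacks it (SE2′), the resulting C8 cation is stabilised by the C12–Si bond and loses the silyl group to triflate, which moves the alkene to C8=C12 and regenerates TMSOTf. The closest known reaction type is the Hosomi–Sakurai allylation of oxocarbenium ions generated from α-acyloxy or α-halo ethers. No ring is closed. The new stereocentre C9 is controlled by the cis-fused decalin: the electrophile should enter on the convex face, syn to C10–CH3 and C5–H, because the concave face of C9 is covered by ring A, in particular by C4 and its axial methyl lying 1,3 to C9, so that C11 ends cis to the angular methyl as in the target. The step needs γ- over α-attack and a single alkene position, both fixed by silicon (β-silyl cation, loss of Si only), and it needs C–C bond formation to outrun protodesilylation and arylation of the coumarin, which the hindered pyridine base, the low temperature and the nucleophilicity of the allylsilane should secure.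

**Compound list**

1 | 6-methoxy-3,4-dihydronaphthalen-2(1H)-one | COc1ccc2CC(=O)CCc2c1 | starting material
2 | 6-methoxy-1,1-dimethyl-3,4-dihydronaphthalen-2(1H)-one | COc1ccc2C(C)(C)C(=O)CCc2c1 | intermediate
3 | (2S)-6-methoxy-1,1-dimethyl-1,2,3,4-tetrahydronaphthalen-2-ol | COc1ccc2C(C)(C)[C@@H](O)CCc2c1 | intermediate
4 | (2S)-6-methoxy-1,1-dimethyl-1,2,3,4,5,8-hexahydronaphthalen-2-ol (enol ether) | COC1=CCC2=C(C1)CC[C@H](O)C2(C)C | intermediate (not isolated)
5 | (6S)-6-hydroxy-5,5-dimethyl-3,4,5,6,7,8-hexahydronaphthalen-2(1H)-one | O=C1CCC2=C(C1)CC[C@H](O)C2(C)C | intermediate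
6 | (4aR,6S)-6-hydroxy-5,5-dimethyl-4,4a,5,6,7,8-hexahydronaphthalen-2(3H)-one | O=C1C=C2CC[C@H](O)C(C)(C)[C@@H]2CC1 | intermediate
7 | (2S,8aR)-1,1-dimethyl-6-oxo-1,2,3,4,6,7,8,8a-octahydronaphthalen-2-yl acetate | O=C1C=C2CC[C@H](OC(C)=O)C(C)(C)[C@@H]2CC1 | intermediate
8 | lithium (4aR,6S,8aR)-6-acetoxy-5,5,8a-trimethyl-3,4,4a,5,6,7,8,8a-octahydronaphthalen-2-olate (Δ8(9) enolate) | [Li]OC1=C[C@]2(C)CC[C@H](OC(C)=O)C(C)(C)[C@@H]2CC1 | intermediate (not isolated)
9 | (2S,4aR,8aR)-1,1,4a-trimethyl-6-{[(trifluoromethyl)sulfonyl]oxy}-1,2,3,4,4a,7,8,8a-octahydronaphthalen-2-yl acetate | O=S(=O)(OC1=C[C@]2(C)CC[C@H](OC(C)=O)C(C)(C)[C@@H]2CC1)C(F)(F)F | intermediate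
10 | (2S,4aS,8aR)-1,1,4a-trimethyl-6-[(trimethylsilyl)methyl]-1,2,3,4,4a,7,8,8a-octahydronaphthalen-2-yl acetate | C[Si](C)(C)CC1=C[C@]2(C)CC[C@H](OC(C)=O)C(C)(C)[C@@H]2CC1 | intermediate
11 | isofraxidin (7-hydroxy-6,8-dimethoxy-2H-chromen-2-one) | COc1cc2ccc(=O)oc2c(OC)c1O | starting material
12 | [(6,8-dimethoxy-2-oxo-2H-chromen-7-yl)oxy]methyl 2,2-dimethylpropanoate | CC(C)(C)C(=O)OCOc1c(OC)cc2ccc(=O)oc2c1OC | intermediate
13 | [(6,8-dimethoxy-2-oxo-2H-chromen-7-yl)oxy]methylium trifluoromethanesulfonate (oxocarbenium ion pair) | C=[O+]c1c(OC)cc2ccc(=O)oc2c1OC.[O-]S(=O)(=O)C(F)(F)F | intermediate (not isolated)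
14 | (2S,4aR,5R,8aR)-5-{[(6,8-dimethoxy-2-oxo-2H-chromen-7-yl)oxy]methyl}-1,1,4a-trimethyl-6-methylidenedecahydronaphthalen-2-yl acetate | C=C1CC[C@H]2C(C)(C)[C@@H](OC(C)=O)CC[C@@]2(C)[C@@H]1COc1c(OC)cc2ccc(=O)oc2c1OC | target

**Step count**

Total: 9 steps. Longest linear sequence: 8 steps (steps 1–7 and 9).

**Steps most likely to fail**

Step 4. The catalyst may not fully control the protonation of the hindered, neopentyl γ-carbon, and the product may re-enter the dienamine and drift towards the only weakly biased thermodynamic ratio, so that the two C5 epimers form together. The fallback replaces catalyst control by substrate control with recycling. It sets out from 5, which is equilibrated with DBU in toluene to a mixture of 6 and its ring-fusion epimer (4aS,6S)-6-hydroxy-5,5-dimethyl-4,4a,5,6,7,8-hexahydronaphthalen-2(3H)-one F1. The isomer 6, with the hydroxyl equatorial, should be the slightly favoured one. The two are separated by chromatography and F1 is returned to the DBU equilibration, because C5 stays epimerisable through the dienolate while C3 is fixed. The fallback comes back to the route at 6.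

Step 9. Facial selectivity at C9 may be eroded, since the convex approach passes the vicinal pseudoaxial C10 methyl; the allylsilane may be protodesilylated by adventitious acid; or the cation may be consumed by arylation of the coumarin. The fallback forms the C9–C11 bond with a small one-carbon electrophile and attaches the coumarin afterwards. It sets out from 10, which with monomeric formaldehyde (paraformaldehyde, Me2AlCl, CH2Cl2, −78 → 0 °C) should give in the same SE2′ sense the primary alcohol (2S,4aR,5R,8aR)-5-(hydroxymethyl)-1,1,4a-trimethyl-6-methylidenedecahydronaphthalen-2-yl acetate F2. Mitsunobu etherification of F2 with isofraxidin 11 (PPh3, DIAD, THF) then comes back to the route at 14.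

Step 6. Conjugate addition at the congested β-carbon C10 may be slow, which leaves room for 1,2-addition, attack on the acetate, or equilibration of the enolate towards C7 before O-triflation. The fallback separates C–C bond formation from sulfonylation. It sets out from 7, which with Me2CuLi and TMSCl (THF, −78 °C) should add faster and be trapped at once as the silyl enol ether (2S,4aR,8aR)-1,1,4a-trimethyl-6-[(trimethylsilyl)oxy]-1,2,3,4,4a,7,8,8a-octahydronaphthalen-2-yl acetate F3, which locks the Δ8(9) regiochemistry. Fluoride-triggered triflation of F3 (CsF, PhNTf2, DME, rt) comes back to the route at 9.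

**Further compounds**

F1 | step 4 | (4aS,6S)-6-hydroxy-5,5-dimethyl-4,4a,5,6,7,8-hexahydronaphthalen-2(3H)-one | O=C1C=C2CC[C@H](O)C(C)(C)[C@H]2CC1
F2 | step 9 | (2S,4aR,5R,8aR)-5-(hydroxymethyl)-1,1,4a-trimethyl-6-methylidenedecahydronaphthalen-2-yl acetate | C=C1CC[C@H]2C(C)(C)[C@@H](OC(C)=O)CC[C@@]2(C)[C@@H]1CO
F3 | step 6 | (2S,4aR,8aR)-1,1,4a-trimethyl-6-[(trimethylsilyl)oxy]-1,2,3,4,4a,7,8,8a-octahydronaphthalen-2-yl acetate | C[Si](C)(C)OC1=C[C@]2(C)CC[C@H](OC(C)=O)C(C)(C)[C@@H]2CC1
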